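**Plan**
Retrosynthesis: the S–O bond of the 3-sulfate is cut first, then ring A is taken apart at C4a–C5, C5–C6, C7–C8 and C8–C8a (ketene plus ynol ether benzannulation), and last the C2–aryl bond (cross-coupling), which leads back to kojic acid.
Forward: ring C is kojic acid itself, ring B is attached to it by Suzuki coupling, and ring A is closed last on the pyranone by a photo-Wolff/vinylketene benzannulation with a siloxyacetylene; debenzylation, 3-O-sulfation and desilylation finish the route.
Enabling feature: ring C is a 3-oxygenated 4-pyranone with one free C–H carbon (C4a) next to the C4 carbonyl, and ring A carries oxygen at C5 and C7 in a meta relation, which is the pattern such a benzannulation delivers, with the two oxygens differently masked.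
Stereochemistry: the target has no stereocentre; only regiochemistry has to be controlled, and it comes from the polarity of the ynol ether.

Key step: step 7

Assumption: the target is drawn as the free hydrogen sulfate; because such acids hydrolyse autocatalytically, the sulfate is carried as its pyridinium salt and the acid form is liberated only in the last operation, cold, and kept as a lyophilisate.

**Route**

Step 1
Reactants: 1 acetylene; 2 triisopropylsilyl trifluoromethanesulfonate
Product: 5 (triisopropylsilyloxy)acetylene, via lithium acetylide 3 (not isolated), via lithium ethynolate 4 (not isolated)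
Conditions: 1 (excess), n-BuLi, THF, −78 °C; t-BuOOLi (from t-BuOOH + LiN(SiMe3)2, THF, −78 °C), −78 → −10 °C; 2, −78 → 0 °C; distil
Reagents that add atoms: n-butyllithium, [Li]CCCC (lithium of 3 and 4); tert-butyl hydroperoxide, CC(C)(C)OO (the oxygen atom)
Why: Monolithium acetylide should be oxidised at carbon by the electrophilic peroxide oxygen of t-BuOOLi (Julia oxidation of lithium acetylides to ynolates), and the hard, bulky silyl triflate should then silylate the ynolate on oxygen, as in the standard preparation of triisopropylsilyl ynol ethers.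

Step 2
Reactants: 6 kojic acid
Product: 7 6-bromo-5-hydroxy-2-(hydroxymethyl)-4H-pyran-4-one
Conditions: NBS, MeCN, 0 → 25 °C
Reagents that add atoms: N-bromosuccinimide, O=C1CCC(=O)N1Br
Why: Electrophilic bromination of the enolic 5-hydroxy-4-pyranone should go to C6, the carbon ortho to the enol hydroxyl, where kojic acid reacts with electrophiles (Mannich reaction, hydroxymethylation, halogenation).

Step 3
Reactants: 7 6-bromo-5-hydroxy-2-(hydroxymethyl)-4H-pyran-4-one
Product: 8 5-(benzyloxy)-6-bromo-2-(hydroxymethyl)-4H-pyran-4-one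
Conditions: BnBr, K2CO3, DMF, 25 °C
Reagents that add atoms: benzyl bromide, BrCc1ccccc1
Why: Williamson etherification, in which carbonate deprotonates only the acidic enolic hydroxyl, so that the primary alcohol stays free.

Step 4
Reactants: 8 5-(benzyloxy)-6-bromo-2-(hydroxymethyl)-4H-pyran-4-one; 9 4-methoxyphenylboronic acid
Product: 10 5-(benzyloxy)-2-(hydroxymethyl)-6-(4-methoxyphenyl)-4H-pyran-4-one
Conditions: Pd(PPh3)4 (5 mol %), K2CO3, 1,4-dioxane/H2O, 85 °C
Reagents that add atoms: none
Why: Suzuki–Miyaura coupling, in which the C6–Br bond of the β-bromo enone should add readily to zerovalent palladium while the free alcohol and the benzyl ether are spectators.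

Step 5
Reactants: 10 5-(benzyloxy)-2-(hydroxymethyl)-6-(4-methoxyphenyl)-4H-pyran-4-one
Product: 11 5-(benzyloxy)-6-(4-methoxyphenyl)-4-oxo-4H-pyran-2-carboxylic acid
Conditions: CrO3, H2SO4, H2O, acetone, 0 → 25 °C
Reagents that add atoms: chromium trioxide, O=[Cr](=O)=O, and water, O (the second carboxyl oxygen)
Why: Jones oxidation of the primary alcohol through the aldehyde hydrate to the acid, the standard conversion of O-benzylkojic acid into O-benzylcomenic acid, which the benzyl ether, the anisyl ring and the pyranone should tolerate in the cold.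

Step 6
Reactants: 11 5-(benzyloxy)-6-(4-methoxyphenyl)-4-oxo-4H-pyran-2-carboxylic acid; 12 trimethylsilyldiazomethane
Product: 14 5-(benzyloxy)-2-(diazoacetyl)-6-(4-methoxyphenyl)-4H-pyran-4-one, via acid chloride 13 (not isolated)
Conditions: (COCl)2, DMF (cat.), CH2Cl2, 0 → 25 °C; concentrate; 12 (2.2 equiv), THF/MeCN, 0 °C
Reagents that add atoms: oxalyl chloride, O=C(Cl)C(Cl)=O (chlorine of 13)
Why: Acid chloride formation by the chloroiminium from oxalyl chloride and DMF, then C-acylation of trimethylsilyldiazomethane with loss of the silyl group (Arndt–Eistert-type diazo ketone synthesis); the acid chloride has no α-hydrogen, so no ketene can form at this stage.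

Step 7
Reactants: 14 5-(benzyloxy)-2-(diazoacetyl)-6-(4-methoxyphenyl)-4H-pyran-4-one; 5 (triisopropylsilyloxy)acetylene
Product: 19 3-(benzyloxy)-5-hydroxy-2-(4-methoxyphenyl)-7-(triisopropylsilyloxy)-4H-chromen-4-one, via pyranonylketene 15 (not isolated), via siloxycyclobutenone 16 (not isolated), via dienylketene 17 (not isolated), via keto tautomer 18 (not isolated)
Conditions: hν (blue LEDs, 450 nm), 5 (2.5 equiv), degassed ClCH2CH2Cl, 25 °C; then 80 °C
Reagents that add atoms: none
Why: Excitation of the diazo ketone expels N2 and the pyranonyl group migrates (Wolff rearrangement, new C8–C8a bond) to give ketene 15, which adds the siloxyalkyne [2+2] (C5–C6 and C7–C8) to give cyclobutenone 16; this opens by conrotatory 4π cleavage to dienylketene 17, which closes by 6π electrocyclisation (C4a–C5) to dienone 18 and enolises to the phenol. This is the photochemical Danheiser benzannulation of unsaturated α-diazo ketones with siloxyalkynes, and the closest cases are 2-furyl and other heteroaryl diazo ketones, which give benzo-fused heterocycles with the same hydroxy/silyloxy pattern. Ring A, the only ring that persists, is closed by the thermal disrotatory 6π electrocyclisation of the ketene carbon onto C4a; the four-membered ring of 16 is transient. No stereocentre remains, since the sp3 carbons of 16 and 18 are lost on ring opening and enolisation. The required regiochemistry, silyloxy at C7 meta to the C5 hydroxyl, follows from the polarity of the ynol ether, whose unsubstituted carbon is the nucleophile and bonds to the ketene carbonyl carbon, and the closure has only one terminus, the single C–H carbon of the pyranone. Blue light is chosen because only the diazo ketone absorbs there, which spares the pyranone and 3-benzyloxychromone chromophores, and the final warming drives remaining 16 to the phenol, helped by aromatisation and the hydrogen bond from C5–OH to the C4 carbonyl.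

Step 8
Reactants: 19 3-(benzyloxy)-5-hydroxy-2-(4-methoxyphenyl)-7-(triisopropylsilyloxy)-4H-chromen-4-one
Product: 20 3,5-dihydroxy-2-(4-methoxyphenyl)-7-(triisopropylsilyloxy)-4H-chromen-4-one
Conditions: H2 (1 atm), 10% Pd/C, EtOAc, 25 °C
Reagents that add atoms: none
Why: Hydrogenolysis of the benzyl ether on palladium, under which the aryl silyl ether, the methyl ether and the C2–C3 double bond of the flavone should stay intact.

Step 9
Reactants: 20 3,5-dihydroxy-2-(4-methoxyphenyl)-7-(triisopropylsilyloxy)-4H-chromen-4-one
Product: 21 pyridinium 5-hydroxy-2-(4-methoxyphenyl)-4-oxo-7-(triisopropylsilyloxy)-4H-chromen-3-yl sulfate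
Conditions: SO3·pyridine (5 equiv), pyridine, 25 → 40 °C
Reagents that add atoms: sulfur trioxide pyridine complex, [O-]S(=O)(=O)[n+]1ccccc1
Why: O-Sulfonation with an SO3–amine complex should take the 3-hydroxyl only, because the 5-hydroxyl is locked in a six-membered hydrogen bond to the C4 carbonyl and is inert to this reagent, and the 7-oxygen is silylated.

Step 10
Reactants: 21 pyridinium 5-hydroxy-2-(4-methoxyphenyl)-4-oxo-7-(triisopropylsilyloxy)-4H-chromen-3-yl sulfate
Product: 22 kaempferide 3-O-sulfate
Conditions: HF·pyridine, pyridine, THF, 0 → 25 °C; then sulfonic acid cation-exchange resin (H+ form), MeOH/H2O, 0 °C; lyophilise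
Reagents that add atoms: none
Why: Fluoride-mediated cleavage of the aryl silyl ether (driven by the Si–F bond) should leave the sulfate monoester anion untouched under buffered anhydrous conditions, and cold exchange of pyridinium for a proton then gives the acid form.

**Compound list**
1 | acetylene | C#C | starting material
2 | triisopropylsilyl trifluoromethanesulfonate | CC(C)[Si](OS(=O)(=O)C(F)(F)F)(C(C)C)C(C)C | starting material
3 | lithium acetylide | [Li]C#C | intermediate
4 | lithium ethynolate | [Li+].[O-]C#C | intermediate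
5 | (triisopropylsilyloxy)acetylene | C#CO[Si](C(C)C)(C(C)C)C(C)C | intermediate
6 | kojic acid, 5-hydroxy-2-(hydroxymethyl)-4H-pyran-4-one | OCc1cc(=O)c(O)co1 | starting material
7 | 6-bromo-5-hydroxy-2-(hydroxymethyl)-4H-pyran-4-one | OCc1cc(=O)c(O)c(Br)o1 | intermediate
8 | 5-(benzyloxy)-6-bromo-2-(hydroxymethyl)-4H-pyran-4-one | OCc1cc(=O)c(OCc2ccccc2)c(Br)o1 | intermediate
9 | 4-methoxyphenylboronic acid | COc1ccc(B(O)O)cc1 | starting material
10 | 5-(benzyloxy)-2-(hydroxymethyl)-6-(4-methoxyphenyl)-4H-pyran-4-one | OCc1cc(=O)c(OCc2ccccc2)c(-c2ccc(OC)cc2)o1 | intermediate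
11 | 5-(benzyloxy)-6-(4-methoxyphenyl)-4-oxo-4H-pyran-2-carboxylic acid | OC(=O)c1cc(=O)c(OCc2ccccc2)c(-c2ccc(OC)cc2)o1 | intermediate
12 | trimethylsilyldiazomethane | C[Si](C)(C)C=[N+]=[N-] | starting material
13 | 5-(benzyloxy)-6-(4-methoxyphenyl)-4-oxo-4H-pyran-2-carbonyl chloride | ClC(=O)c1cc(=O)c(OCc2ccccc2)c(-c2ccc(OC)cc2)o1 | intermediate
14 | 5-(benzyloxy)-2-(diazoacetyl)-6-(4-methoxyphenyl)-4H-pyran-4-one | [N-]=[N+]=CC(=O)c1cc(=O)c(OCc2ccccc2)c(-c2ccc(OC)cc2)o1 | intermediate
15 | 5-(benzyloxy)-6-(4-methoxyphenyl)-2-(2-oxoethenyl)-4H-pyran-4-one (pyranonylketene) | O=C=Cc1cc(=O)c(OCc2ccccc2)c(-c2ccc(OC)cc2)o1 | intermediate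
16 | 4-[5-(benzyloxy)-6-(4-methoxyphenyl)-4-oxo-4H-pyran-2-yl]-3-(triisopropylsilyloxy)cyclobut-2-en-1-one, racemic | O=C1C=C(O[Si](C(C)C)(C(C)C)C(C)C)C1c1cc(=O)c(OCc2ccccc2)c(-c2ccc(OC)cc2)o1 | intermediate
17 | (1E)-5-(benzyloxy)-6-(4-methoxyphenyl)-2-[4-oxo-2-(triisopropylsilyloxy)buta-1,3-dien-1-yl]-4H-pyran-4-one, ketene carbon cis to the pyranonyl group | O=C=C/C(O[Si](C(C)C)(C(C)C)C(C)C)=C\c1cc(=O)c(OCc2ccccc2)c(-c2ccc(OC)cc2)o1 | intermediate
18 | 3-(benzyloxy)-2-(4-methoxyphenyl)-7-(triisopropylsilyloxy)-4aH-chromene-4,5-dione, racemic | COc1ccc(cc1)C1=C(OCc2ccccc2)C(=O)C2C(=O)C=C(O[Si](C(C)C)(C(C)C)C(C)C)C=C2O1 | intermediate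
19 | 3-(benzyloxy)-5-hydroxy-2-(4-methoxyphenyl)-7-(triisopropylsilyloxy)-4H-chromen-4-one | COc1ccc(-c2oc3cc(O[Si](C(C)C)(C(C)C)C(C)C)cc(O)c3c(=O)c2OCc2ccccc2)cc1 | intermediate
20 | 3,5-dihydroxy-2-(4-methoxyphenyl)-7-(triisopropylsilyloxy)-4H-chromen-4-one | COc1ccc(-c2oc3cc(O[Si](C(C)C)(C(C)C)C(C)C)cc(O)c3c(=O)c2O)cc1 | intermediate
21 | pyridinium 5-hydroxy-2-(4-methoxyphenyl)-4-oxo-7-(triisopropylsilyloxy)-4H-chromen-3-yl sulfate | COc1ccc(-c2oc3cc(O[Si](C(C)C)(C(C)C)C(C)C)cc(O)c3c(=O)c2OS(=O)(=O)[O-])cc1.c1cc[nH+]cc1 | intermediate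
22 | kaempferide 3-O-sulfate, 5,7-dihydroxy-2-(4-methoxyphenyl)-4-oxo-4H-chromen-3-yl hydrogen sulfate | COc1ccc(-c2oc3cc(O)cc(O)c3c(=O)c2OS(=O)(=O)O)cc1 | target

**Count**
Total steps: 10. Longest linear sequence: 9 steps (kojic acid 6 to 22, steps 2–10); step 1 is a one-step side branch that joins at step 7.

**Steps most likely to fail**

Step 7. The pyranone or the 3-benzyloxy carbonyl chromophore may compete for light and undergo photoisomerisation or hydrogen abstraction from the benzylic CH2. Closure onto the pyranone carbon may also be slow enough for the ketene to dimerise or to acylate the product phenol, although chelation of the C5 hydroxyl should limit the latter. The fallback makes the same ketene in the dark by dehydrochlorination. It sets out from diazo ketone 14. Silver benzoate (AgO2CPh) with Et3N in aqueous dioxane should give the homologous [5-(benzyloxy)-6-(4-methoxyphenyl)-4-oxo-4H-pyran-2-yl]acetic acid F1 by Arndt–Eistert rearrangement; it is kept cold because it is a vinylogous β-keto acid. Oxalyl chloride with catalytic DMF converts it into [5-(benzyloxy)-6-(4-methoxyphenyl)-4-oxo-4H-pyran-2-yl]acetyl chloride F2. Slow addition of F2 to i-Pr2NEt and siloxyalkyne 5 in toluene at 25 °C, then warming to 80 °C, should generate ketene 15 and run the same cascade through 16, 17 and 18. The fallback returns to the route at 19.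

Step 1. Monolithium acetylide may disproportionate to Li2C2 during the warm-up that the oxidation needs, and the unhindered parent ynolate may be silylated partly on carbon to give a silylketene. The fallback blocks the second acetylenic position with a removable silyl group. It sets out from triflate 2 and commercial trimethylsilylacetylene. n-BuLi gives lithium (trimethylsilyl)acetylide F3, which does not disproportionate. Oxidation with t-BuOOLi gives lithium (trimethylsilyl)ethynolate F4, and O-silylation with 2 gives trimethyl[(triisopropylsilyloxy)ethynyl]silane F5. Selective removal of the alkynyl trimethylsilyl group with K2CO3 in MeOH at 0 °C, which the hindered Si–O bond should survive, returns to the route at 5.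

Step 9. Sulfation of the hydrogen-bonded and flanked 3-hydroxyl may be incomplete; the aryl silyl ether may be lost on prolonged exposure to base, which would open the 7-hydroxyl to sulfation; and the ionic product may lose sulfate during purification and the later acidification. The fallback carries the sulfate as a neutral, chromatographable diester. It sets out from 20. 2,2,2-Trichloroethyl chlorosulfate with Et3N and DMAP in THF should give 5-hydroxy-2-(4-methoxyphenyl)-4-oxo-7-(triisopropylsilyloxy)-4H-chromen-3-yl 2,2,2-trichloroethyl sulfate F6. HF·pyridine then removes the silyl ether to give 5,7-dihydroxy-2-(4-methoxyphenyl)-4-oxo-4H-chromen-3-yl 2,2,2-trichloroethyl sulfate F7. Reductive cleavage with Zn dust and HCO2NH4 in MeOH gives ammonium 5,7-dihydroxy-2-(4-methoxyphenyl)-4-oxo-4H-chromen-3-yl sulfate F8, and cold cation exchange (H+ form) returns to the route at 22.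

**Further compounds**
F1 | step 7 | [5-(benzyloxy)-6-(4-methoxyphenyl)-4-oxo-4H-pyran-2-yl]acetic acid | OC(=O)Cc1cc(=O)c(OCc2ccccc2)c(-c2ccc(OC)cc2)o1
F2 | step 7 | [5-(benzyloxy)-6-(4-methoxyphenyl)-4-oxo-4H-pyran-2-yl]acetyl chloride | ClC(=O)Cc1cc(=O)c(OCc2ccccc2)c(-c2ccc(OC)cc2)o1
F3 | step 1 | lithium (trimethylsilyl)acetylide | C[Si](C)(C)C#C[Li]
F4 | step 1 | lithium (trimethylsilyl)ethynolate | C[Si](C)(C)C#C[O-].[Li+]
F5 | step 1 | trimethyl[(triisopropylsilyloxy)ethynyl]silane | C[Si](C)(C)C#CO[Si](C(C)C)(C(C)C)C(C)C
F6 | step 9 | 5-hydroxy-2-(4-methoxyphenyl)-4-oxo-7-(triisopropylsilyloxy)-4H-chromen-3-yl 2,2,2-trichloroethyl sulfate | COc1ccc(-c2oc3cc(O[Si](C(C)C)(C(C)C)C(C)C)cc(O)c3c(=O)c2OS(=O)(=O)OCC(Cl)(Cl)Cl)cc1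
F7 | step 9 | 5,7-dihydroxy-2-(4-methoxyphenyl)-4-oxo-4H-chromen-3-yl 2,2,2-trichloroethyl sulfate | COc1ccc(-c2oc3cc(O)cc(O)c3c(=O)c2OS(=O)(=O)OCC(Cl)(Cl)Cl)cc1
F8 | step 9 | ammonium 5,7-dihydroxy-2-(4-methoxyphenyl)-4-oxo-4H-chromen-3-yl sulfate | COc1ccc(-c2oc3cc(O)cc(O)c3c(=O)c2OS(=O)(=O)[O-])cc1.[NH4+]
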